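**Plan**

- Retrosynthesis: the C5 phenol is masked as a methyl ether. The pyranone is opened at O1–C2 to an ortho-hydroxyaryl ynone. The ynone is cut at C8a–O1 and C4a–C4 together, giving 3-methoxybenzyne and octadec-2-ynoic acid. The acid is cut at C3–C4 to 1-heptadecyne and CO2.
- Enabling feature: ring A carries three contiguous substituents (C5–OH, the C4 acyl carbon on C4a, O1 on C8a). C4a–C4 and C8a–O1 sit on neighbouring arene carbons beside the C5 oxygen, which are the two carbons of a 3-alkoxy aryne, and C4 and O1 are the acyl carbon and hydroxyl oxygen of one carboxyl group.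
- Forward: the aryne precursor is built from 3-methoxyphenol and the C18 ynoic acid from 1-heptadecyne. The aryne insertion joins the two fragments without closing a ring. The pyranone ring then closes at O1–C2, and O-demethylation ends the route.
- Stereochemistry: the target has no stereocentre and no stereogenic double bond, so none has to be set.

Key step: step 5

Remark: atom numbers are those of the chromone (O1, C2, C3, C4, C4a, C5 to C8, C8a); 3-methoxyphenol, 1-heptadecyne and CO2 are taken as purchased.

**Route**

Step 1
Reactants: 1 3-methoxyphenol
Product: 2 3-methoxyphenyl propan-2-ylcarbamate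
Conditions: i-PrNCO, Et3N (cat.), CH2Cl2, rt
Reagents that add atoms: isopropyl isocyanate, CC(C)N=C=O
Why: Base-catalysed addition of the phenol to the isocyanate (carbamoylation) installs a secondary carbamate that directs ortho-metalation in step 2 and can later be removed by a mild E1cB elimination.

Step 2
Reactants: 2 3-methoxyphenyl propan-2-ylcarbamate
Product: 6 3-methoxy-2-(trimethylsilyl)phenyl propan-2-ylcarbamate, via N-silyl carbamate 3 (not isolated), via aryllithium 4 (not isolated), via N-silyl C-silyl carbamate 5 (not isolated)
Conditions: TMSOTf, TMEDA, Et2O, 0 °C → rt; n-BuLi, TMEDA, −78 °C; TMSCl, −78 °C → rt; aq. NaHSO4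
Reagents that add atoms: chlorotrimethylsilane, C[Si](C)(C)Cl
Why: This is a directed ortho-metalation in which in-situ N-silylation first masks the acidic N–H, n-BuLi/TMEDA then removes the C2 proton flanked by the carbamate and methoxy directing groups (the cooperative in-between site), TMSCl traps the aryllithium, and the acidic work-up hydrolyses only the N–Si bond.

Step 3
Reactants: 6 3-methoxy-2-(trimethylsilyl)phenyl propan-2-ylcarbamate
Product: 8 3-methoxy-2-(trimethylsilyl)phenyl trifluoromethanesulfonate, via 3-methoxy-2-(trimethylsilyl)phenol 7 (not isolated)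
Conditions: DBU, Et2NH, MeCN, 40 °C; then PhNTf2, rt
Reagents that add atoms: N-phenylbis(trifluoromethanesulfonimide), O=S(=O)(N(c1ccccc1)S(=O)(=O)C(F)(F)F)C(F)(F)F
Why: DBU removes the carbamate N–H and the aryloxide is expelled by E1cB elimination (the isocyanate being scavenged by diethylamine), after which the phenoxide is O-sulfonylated in the same pot by PhNTf2, a triflating agent mild enough to leave the aryl–silicon bond intact.

Step 4
Reactants: 9 1-heptadecyne; 10 carbon dioxide
Product: 12 octadec-2-ynoic acid, via lithium heptadec-1-yn-1-ide 11 (not isolated)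
Conditions: n-BuLi, THF, −78 °C; CO2, −78 °C → rt; aq. HCl
Reagents that add atoms: none
Why: Deprotonation of the terminal alkyne with n-BuLi and carboxylation of the lithium acetylide with CO2 is the standard one-carbon homologation to an alk-2-ynoic acid and forms the bond that becomes C3–C4.

Step 5
Reactants: 8 3-methoxy-2-(trimethylsilyl)phenyl trifluoromethanesulfonate; 12 octadec-2-ynoic acid
Product: 15 1-(2-hydroxy-6-methoxyphenyl)octadec-2-yn-1-one, via cesium octadec-2-ynoate 13 (not isolated), via 3-methoxybenzyne 14 (not isolated)
Conditions: 12 (1.5 equiv), Cs2CO3 (0.5 equiv per acid), MeOH, rt, then evaporation and PhMe azeotrope; 8 (1 equiv), dried CsF (3 equiv), THF, 65 °C, sealed tube; cold 1 M HCl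
Reagents that add atoms: none
Why: Fluoride removes the silyl group of 8 and triflate leaves to give aryne 14; the carboxylate oxygen of 13 adds to the aryne carbon remote from the methoxy group, the aryl anion formed next to OMe attacks the adjacent ester carbonyl, and the strained four-membered alkoxide opens to the ortho-acyl phenoxide, a net insertion of the aryne into the acyl C–O bond that forms C8a–O1 and C4a–C4 in one operation. The closest known reaction type is the CsF-mediated insertion of arynes from ortho-silylaryl triflates into the C–O bond of carboxylic acids to give ortho-hydroxyaryl ketones, an aryne counterpart of the anionic Fries shift. No ring of the product closes (the four-membered ring is a transient, formed 4-exo-trig and reopened) and no stereocentre is created. Regioselectivity on the unsymmetrical aryne is required and should come from the inductively withdrawing C3 methoxy group, which directs the nucleophile to the distal aryne carbon so that the negative charge develops beside oxygen and the acyl group ends up between OMe and the new phenol. Chemoselectivity is also required, because the aryl anion could be protonated to an aryl ester and the phenoxide could add to its own triple bond; charging the acid as its dried cesium salt leaves no O–H or H–F acid in the flask to complete either process, which also allows a moderate temperature, and the cold acidic quench should deliver the hydrogen-bonded phenol 15.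

Step 6
Reactants: 15 1-(2-hydroxy-6-methoxyphenyl)octadec-2-yn-1-one
Product: 17 5-methoxy-2-pentadecyl-4H-chromen-4-one, via β-diethylamino enone 16 (not isolated)
Conditions: Et2NH, EtOH, rt → reflux
Reagents that add atoms: none
Why: Diethylamine adds in conjugate fashion to the ynone to give the β-amino enone, and the phenol oxygen then attacks the same β-carbon in a 6-endo-trig addition–elimination (oxa-Michael addition with loss of the amine) that forms O1–C2 and the pyranone ring while avoiding the 5-exo-dig closure open to a free phenoxide.

Step 7
Reactants: 17 5-methoxy-2-pentadecyl-4H-chromen-4-one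
Product: 18 5-hydroxy-2-pentadecyl-4H-chromen-4-one
Conditions: BBr3, CH2Cl2, −78 → 0 °C; H2O
Reagents that add atoms: none
Why: BBr3-mediated aryl methyl ether cleavage is assisted here by chelation of boron between the C5 oxygen and the peri C4 carbonyl, bromide removes the methyl group by SN2 attack, and aqueous work-up frees the hydrogen-bonded phenol without touching the pyranone or the alkyl chain.

**Compound list**

1 | 3-methoxyphenol | COc1cccc(O)c1 | starting material
2 | 3-methoxyphenyl propan-2-ylcarbamate | COc1cccc(OC(=O)NC(C)C)c1 | intermediate
3 | 3-methoxyphenyl N-(propan-2-yl)-N-(trimethylsilyl)carbamate | COc1cccc(OC(=O)N(C(C)C)[Si](C)(C)C)c1 | intermediate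
4 | {2-methoxy-6-[(propan-2-yl)(trimethylsilyl)carbamoyloxy]phenyl}lithium | COc1cccc(OC(=O)N(C(C)C)[Si](C)(C)C)c1[Li] | intermediate
5 | 3-methoxy-2-(trimethylsilyl)phenyl N-(propan-2-yl)-N-(trimethylsilyl)carbamate | COc1cccc(OC(=O)N(C(C)C)[Si](C)(C)C)c1[Si](C)(C)C | intermediate
6 | 3-methoxy-2-(trimethylsilyl)phenyl propan-2-ylcarbamate | COc1cccc(OC(=O)NC(C)C)c1[Si](C)(C)C | intermediate
7 | 3-methoxy-2-(trimethylsilyl)phenol | COc1cccc(O)c1[Si](C)(C)C | intermediate
8 | 3-methoxy-2-(trimethylsilyl)phenyl trifluoromethanesulfonate | COc1cccc(OS(=O)(=O)C(F)(F)F)c1[Si](C)(C)C | intermediate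
9 | 1-heptadecyne | CCCCCCCCCCCCCCCC#C | starting material
10 | carbon dioxide | O=C=O | starting material
11 | lithium heptadec-1-yn-1-ide | CCCCCCCCCCCCCCCC#C[Li] | intermediate
12 | octadec-2-ynoic acid | CCCCCCCCCCCCCCCC#CC(=O)O | intermediate
13 | cesium octadec-2-ynoate | CCCCCCCCCCCCCCCC#CC(=O)[O-].[Cs+] | intermediate
14 | 3-methoxybenzyne (1-methoxy-2,3-didehydrobenzene) | COC1=CC=CC#C1 | intermediate
15 | 1-(2-hydroxy-6-methoxyphenyl)octadec-2-yn-1-one | CCCCCCCCCCCCCCCC#CC(=O)c1c(O)cccc1OC | intermediate
16 | (E)-3-(diethylamino)-1-(2-hydroxy-6-methoxyphenyl)octadec-2-en-1-one | CCCCCCCCCCCCCCC/C(N(CC)CC)=C\C(=O)c1c(O)cccc1OC | intermediate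
17 | 5-methoxy-2-pentadecyl-4H-chromen-4-one | CCCCCCCCCCCCCCCc1cc(=O)c2c(OC)cccc2o1 | intermediate
18 | 5-hydroxy-2-pentadecyl-4H-chromen-4-one | CCCCCCCCCCCCCCCc1cc(=O)c2c(O)cccc2o1 | target

**Step count**

Total steps: 7. Longest linear sequence: 6 steps (steps 1, 2, 3, 5, 6, 7; 1 → 2 → 6 → 8 → 15 → 17 → 18). The acid branch (step 4) joins at step 5.

**Steps most likely to fail**

Step 5 (aryne insertion).
- What may go wrong: adventitious proton sources such as wet CsF would let the phenoxide add to its own triple bond in the insertion pot, with no control between the 5-exo and 6-endo modes. The product phenoxide could be O-arylated by a second aryne. The aryl anion could be protonated to the aryl ester instead of undergoing the acyl shift.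
- First adjustment: if insertion is slow at 65 °C, the temperature would be raised towards 125 °C.
- Fallback, palladium-catalysed carbonylative alkyne coupling instead of the aryne insertion: it sets out from 6 (with 9) and returns at 17.
  - Ipso-iododesilylation of 6 with ICl (CH2Cl2, 0 °C) should give 2-iodo-3-methoxyphenyl propan-2-ylcarbamate F1.
  - Carbamate cleavage as in step 3 (DBU, Et2NH, MeCN, 40 °C) should give 2-iodo-3-methoxyphenol F2.
  - F2, alkyne 9 and carbon monoxide would be joined by a carbonylative Sonogashira coupling with PdCl2(PPh3)2 as catalyst in Et2NH. The ynone 15 formed in the flask is carried by the amine through 16 to the chromone 17, and the route resumes at step 7.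

Step 6 (pyranone closure).
- What may go wrong: closure in the 5-exo mode at the α-carbon to a 2-alkylidene benzofuran-3-one, or stalling at the β-amino enone because the hydrogen-bonded, ortho-flanked phenol is a weak nucleophile.
- Fallback, cyclodehydration of a 1,3-diketone instead of conjugate addition: it sets out from 15 and returns at 17.
  - Et2NH in EtOH at rt takes 15 to 16, and aqueous HCl in THF hydrolyses the vinylogous amide to 1-(2-hydroxy-6-methoxyphenyl)octadecane-1,3-dione F3.
  - Heating F3 with catalytic H2SO4 in AcOH closes the hemiketal and dehydrates it to 17.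

Step 2 (ortho-silylation).
- What may go wrong: after metalation at the crowded C2 site the carbamoyl group may migrate to carbon on warming (anionic ortho-Fries shift), the flanked aryllithium may be silylated incompletely, or the N-silyl mask may be lost before metalation.
- Fallback, silicon delivered intramolecularly by bromine–lithium exchange and retro-Brook shift, with no carbamate present: it sets out from 1 and returns at 8.
  - MOMCl and i-Pr2NEt in CH2Cl2 give 1-methoxy-3-(methoxymethoxy)benzene F4.
  - n-BuLi in THF at 0 °C metalates between the two ethers to [2-methoxy-6-(methoxymethoxy)phenyl]lithium F5, which is quenched with 1,2-dibromoethane to 2-bromo-1-methoxy-3-(methoxymethoxy)benzene F6.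
  - HCl in MeOH removes the acetal to give 2-bromo-3-methoxyphenol F7.
  - HMDS in THF at reflux gives (2-bromo-3-methoxyphenoxy)trimethylsilane F8.
  - n-BuLi in THF at −78 °C exchanges bromine for lithium to give [2-methoxy-6-(trimethylsilyloxy)phenyl]lithium F9. The silyl group then shifts from oxygen to carbon (retro-Brook rearrangement) to give 7 as its lithium phenoxide, and Tf2O added to the same flask gives 8.

**Further compounds**

F1 | step 5 | 2-iodo-3-methoxyphenyl propan-2-ylcarbamate | COc1cccc(OC(=O)NC(C)C)c1I
F2 | step 5 | 2-iodo-3-methoxyphenol | COc1cccc(O)c1I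
F3 | step 6 | 1-(2-hydroxy-6-methoxyphenyl)octadecane-1,3-dione | CCCCCCCCCCCCCCCC(=O)CC(=O)c1c(O)cccc1OC
F4 | step 2 | 1-methoxy-3-(methoxymethoxy)benzene | COCOc1cccc(OC)c1
F5 | step 2 | [2-methoxy-6-(methoxymethoxy)phenyl]lithium | COCOc1cccc(OC)c1[Li]
F6 | step 2 | 2-bromo-1-methoxy-3-(methoxymethoxy)benzene | COCOc1cccc(OC)c1Br
F7 | step 2 | 2-bromo-3-methoxyphenol | COc1cccc(O)c1Br
F8 | step 2 | (2-bromo-3-methoxyphenoxy)trimethylsilane | COc1cccc(O[Si](C)(C)C)c1Br
F9 | step 2 | [2-methoxy-6-(trimethylsilyloxy)phenyl]lithium | COc1cccc(O[Si](C)(C)C)c1[Li]
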